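## Retrosynthetic overview
- Mitorubrinic acid comes from global deprotection of a bis-TBS / tert-butyl ester precursor (14). The 7R quaternary ester centre is made in one step by enantioselective oxidative dearomatisation of the 7-H azaphilone (6), a 2-methylresorcinol-derived isochromenylium phenolate. A chiral C2-symmetric aryl-λ3-iodane bis(orsellinate) delivers the protected orsellinate to C7.
- The 7-H azaphilone (6) comes from acid cyclodehydration of a 2-(2-oxoalkyl)benzaldehyde (5). This is formed by lateral (benzylic) acylation of the atranol trianion with a fumarate Weinreb amide.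
- Ring order: the arene (atranol) is already present, then the pyran ring (Step 3), then the dearomatised carbocycle with its C7 stereocentre (Step 8).

Assumptions:
- Atranol (4) is commercial. It is also made by Vilsmeier formylation of 2,5-dimethylresorcinol.
- The target C7 is (R) by CIP analysis of the SMILES.
- The enantiomer of iodoarene 12 that gives 7R is found by trying both. Both are available from either lactate enantiomer.

## Route

**Step 1**
Reactants: 1 (mono-tert-butyl fumarate); 2 (N,O-dimethylhydroxylamine hydrochloride)
Product: 3, tert-butyl (E)-4-[methoxy(methyl)amino]-4-oxobut-2-enoate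
Conditions: EDC·HCl, HOBt, iPr2NEt, CH2Cl2, 0 → 25 °C
Reagents that add atoms: 2, CNOC.Cl (numbered reactant)
Why: Standard carbodiimide amide coupling gives the Weinreb amide. The E-alkene is retained and no stereocentre is formed.

**Step 2**
Reactants: 4 (atranol, 2,4-dihydroxy-3,6-dimethylbenzaldehyde); 3
Product: 5, tert-butyl (E)-5-(2-formyl-3,5-dihydroxy-4-methylphenyl)-4-oxopent-2-enoate
Conditions: LiTMP (3.0 equiv), THF, –78 → 0 °C, then 3 (1.1 equiv), –78 → 25 °C; NH4Cl quench
Reagents that add atoms: none
Why: Harris-type lateral metalation gives the trianion (two phenoxides plus the benzylic carbanion), which is acylated on the Weinreb amide carbonyl. The resulting ketone is deprotonated in situ, which prevents over-addition.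
Proposed new method: the same lateral trianion chemistry is known for orsellinate esters, not for a salicylaldehyde. The 2,4-diphenoxide makes the CHO a vinylogous carboxylate, so it resists LiTMP and the carbanion. The closest known reaction is Harris orsellinate trianion acylation.

**Step 3**
Reactant: 5
Product: 6, tert-butyl (E)-3-(6-hydroxy-7-methyl-8-oxo-8H-isochromen-3-yl)acrylate (the 7-H azaphilone, drawn as one tautomer of the 6,8-dione)
Conditions: TsOH·H2O (10 mol%), MeCN, 25 °C; NaHCO3 wash
Reagents that add atoms: none
Why: Acid-catalysed cyclodehydration: the ketone enol adds to the aldehyde and water is lost, giving the isochromenylium. Deprotonation of the phenol gives the neutral quinonoid azaphilone, as in azaphilone biogenesis. No stereocentre is formed, and the tBu ester survives catalytic TsOH at room temperature.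

**Step 4**
Reactant: 7 (orcinol)
Product: 8, orsellinic acid (2,4-dihydroxy-6-methylbenzoic acid)
Conditions: KHCO3, CO2 (10 bar), H2O, 110 °C
Reagents that add atoms: carbon dioxide, O=C=O
Why: Kolbe–Schmitt carboxylation goes ortho to one OH and para to the other, giving the chelated 2,4-dihydroxy isomer.

**Step 5**
Reactant: 8
Product: 9, 2,4-bis(tert-butyldimethylsilyloxy)-6-methylbenzoic acid
Conditions: TBSCl (4 equiv), imidazole, DMF, 25 °C; then K2CO3, MeOH/H2O, and AcOH work-up
Reagents that add atoms: TBSCl, CC(C)(C)[Si](C)(C)Cl
Why: Tris-silylation is followed by mild selective hydrolysis of the labile silyl ester. The aryl TBS ethers survive and mask the phenols against the iodane.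

**Step 6**
Reactants: 10 (2-iodoresorcinol); 11 (ethyl lactate)
Product: 12, diethyl 2,2'-[(2-iodo-1,3-phenylene)bis(oxy)]dipropanoate (C2-symmetric chiral iodoarene)
Conditions: PPh3, DIAD, THF, 0 → 25 °C
Reagents that add atoms: 11, CCOC(=O)C(C)O (numbered reactant)
Why: Double Mitsunobu etherification of the phenols proceeds with inversion at the lactate carbon, giving the C2-symmetric diether.

**Step 7**
Reactant: 12
Product: 13, the iodoarene diacetate, ArI(OAc)2
Conditions: NaBO3·4H2O, AcOH, 40 °C
Reagents that add atoms: acetic acid, CC(=O)O (the two acetate ligands)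
Why: Perborate oxidises the aryl iodide to the λ3-iodane diacetate (Kita-type preparation).

**Step 8 (key step)**
Reactants: 6; 9 (3 equiv); 13 (1.3 equiv, enantiomer chosen for the 7R configuration)
Product: 14, tert-butyl (E)-3-[(7R)-7-{[2,4-bis(TBSO)-6-methylbenzoyl]oxy}-7-methyl-6,8-dioxo-6H-isochromen-3-yl]acrylate
Conditions: (i) 13 + 9, CH2Cl2, 25 °C, 30 min, concentrate to remove AcOH (gives ArI(O2CAr')2); (ii) add 6, CH2Cl2, –40 °C, 12 h
Reagents that add atoms: 9, Cc1cc(O[Si](C)(C)C(C)(C)C)cc(O[Si](C)(C)C(C)(C)C)c1C(=O)O (the acyloxy group is delivered to C7)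
Why: Oxidative dearomatisation of the resorcinol-type azaphilone enol. The nucleophilic C7 (the 2-methyl-1,3-dione enol carbon) attacks the iodane. Enantiofacial discrimination by the chiral ligand sphere sets the C7 quaternary stereocentre, and carboxylate displacement of the iodane gives the 7-acyloxy-6,8-dione.
Proposed new method: the mechanism is C-bound iodane(III) enolate formation, then SN2-type carboxylate delivery or ligand coupling, giving direct α-acyloxylation with stereocontrol from the C2-symmetric lactate ether arms. This avoids acylating a hindered tertiary 7-OH. The closest known reactions are the Wessely/PIDA ortho-acyloxylation of phenols, chiral-iodane α-oxytosylation of ketones, and Kita–Ishihara asymmetric iodane dearomatisation.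

**Step 9**
Reactant: 14
Product: 15, mitorubrinic acid tert-butyl ester
Conditions: HF·pyridine, pyridine, THF, 0 °C, 2 h (plastic vessel)
Reagents that add atoms: none
Why: Fluoride removes both aryl TBS ethers. The tertiary acyloxy centre has no α-H and cannot epimerise, the azaphilone tolerates buffered HF, and the tBu ester is untouched.

**Step 10**
Reactant: 15
Product: 16, mitorubrinic acid (target)
Conditions: TFA/CH2Cl2 (1:4), 1,3,5-trimethoxybenzene (cation scavenger), 0 → 25 °C, 2 h
Reagents that add atoms: none
Why: E1 acidolysis of the tert-butyl ester gives the free (E)-acrylic acid. The azaphilone core, the orsellinate ester and C7 are acid-stable.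

## Compound list
1 | mono-tert-butyl fumarate | OC(=O)/C=C/C(=O)OC(C)(C)C | starting material
2 | N,O-dimethylhydroxylamine hydrochloride | CNOC.Cl | starting material
3 | tert-butyl (E)-4-[methoxy(methyl)amino]-4-oxobut-2-enoate | CON(C)C(=O)/C=C/C(=O)OC(C)(C)C | intermediate
4 | atranol (2,4-dihydroxy-3,6-dimethylbenzaldehyde) | O=Cc1c(C)cc(O)c(C)c1O | starting material
5 | keto-aldehyde, tert-butyl (E)-5-(2-formyl-3,5-dihydroxy-4-methylphenyl)-4-oxopent-2-enoate | O=Cc1c(O)c(C)c(O)cc1CC(=O)/C=C/C(=O)OC(C)(C)C | intermediate
6 | 7-H azaphilone | CC1=C(O)C=C2C=C(/C=C/C(=O)OC(C)(C)C)OC=C2C1=O | intermediate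
7 | orcinol | Cc1cc(O)cc(O)c1 | starting material
8 | orsellinic acid | Cc1cc(O)cc(O)c1C(=O)O | intermediate
9 | 2,4-bis(TBSO)-6-methylbenzoic acid | Cc1cc(O[Si](C)(C)C(C)(C)C)cc(O[Si](C)(C)C(C)(C)C)c1C(=O)O | intermediate
10 | 2-iodoresorcinol | Oc1cccc(O)c1I | starting material
11 | ethyl lactate (one enantiomer; hand of 11–13 not drawn) | CCOC(=O)C(C)O | starting material
12 | chiral iodoarene (C2-symmetric) | CCOC(=O)C(C)Oc1cccc(OC(C)C(=O)OCC)c1I | intermediate (reagent)
13 | chiral iodane diacetate | CCOC(=O)C(C)Oc1cccc(OC(C)C(=O)OCC)c1I(OC(C)=O)OC(C)=O | intermediate (reagent)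
14 | protected ester | Cc1cc(O[Si](C)(C)C(C)(C)C)cc(O[Si](C)(C)C(C)(C)C)c1C(=O)O[C@]1(C)C(=O)C=C2C=C(/C=C/C(=O)OC(C)(C)C)OC=C2C1=O | intermediate
15 | mitorubrinic acid tert-butyl ester | Cc1cc(O)cc(O)c1C(=O)O[C@]1(C)C(=O)C=C2C=C(/C=C/C(=O)OC(C)(C)C)OC=C2C1=O | intermediate
16 | mitorubrinic acid | Cc1cc(O)cc(O)c1C(=O)O[C@]1(C)C(=O)C=C2C=C(/C=C/C(=O)O)OC=C2C1=O | target

## Step count
- Total steps: 10.
- Longest linear sequence: 6 (1 → 2 → 3 → 8 → 9 → 10, starting from 1).

## Three steps most likely to fail
1. **Step 8, enantioselective acyloxylation.** The ee may be modest, or the electron-rich azaphilone may undergo oxidative dimerisation or attack at C5. Fallback: Cu(II)/(–)-sparteine/O2 enantioselective 7-hydroxylation of 6 (Cu-mediated azaphilone dearomatisation). Then acylate the tertiary 7-OH with the acid chloride of 9 (Ghosez reagent, then DMAP), and continue with Steps 9 and 10.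
2. **Step 2, lateral metalation and acylation on the aldehyde-bearing trianion.** The aldehyde may be attacked, or the carbanion may not form. Fallback: build the 2-benzopyrylium by the alkyne route instead. Make the 6-iodo-2,4-bis(MOM)-3-methylbenzaldehyde by directed ortho-iodination, Sonogashira-couple it with tert-butyl (E)-pent-2-en-4-ynoate, remove the MOM groups, and effect Ag(I)/Cu(I) 6-endo cycloisomerisation to 6.
3. **Step 10, final deprotection.** The acyl-activated tertiary ester may migrate or hydrolyse, and tBu+ may alkylate the free orsellinate phenols. Fallback: use allyl ester and allyl aryl ethers throughout instead of the tBu/TBS pair. Remove all of them in one neutral, amine-free Pd(PPh3)4/PhSiH3 step.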